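Ring B numbering used throughout: C1 is the CH2-bearing carbon, C4 the carbinol-bearing carbon, C5 the hydroxyl carbon.

Retrosynthesis: the ring A hydroxyls and the saturated side chain are released last from dibenzyl ether 22 by hydrogenation; ring B is then cut at C2–C3 and C4–C5.
Enabling feature: ring B is a phenol with the carbinol ortho and the CH2Ar group meta to the hydroxyl, so C1, C6, C5 and C2 are the four ring carbons of a 3-substituted 4-chlorocyclobutenone (its C=O becomes C5–OH) and C3–C4 are the two alkene carbons of an alkenylstannane that already holds the tertiary alcohol.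
Fragment 1 (stannane 7): geraniol, Sharpless epoxidation, Appel chlorination, base-induced fragmentation to (S)-dehydrolinalool, hydrostannation.
Fragment 2 (chlorocyclobutenone 18): ring A is bought as aldehyde 8; demethylation, benzylation, reduction, bromination, ethynylation, dichloroketene [2+2] cycloaddition, mono-dechlorination.
Forward order: ring A is present from the start; ring B is the only ring made, in step 12, which also joins the chain; step 13 saturates the chain and removes both benzyl groups.
Stereochemistry: the single stereocentre (S) is set in step 1 by L-(+)-diethyl tartrate, and its C–O bond is never broken afterwards.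

Key step: step 12

Assumption: aldehyde 8 is taken as purchasable; the centres at C4 of cyclobutenones 18 and 19 and at C6 of dienone 21 are left undefined because they vanish on aromatisation; chloroalkenol 4 is drawn as the E isomer, although either alkene geometry leads on to the alkyne.

Step 1
Reactants: 1 geraniol
Product: 2 (2S,3S)-2,3-epoxygeraniol {[(2S,3S)-3-methyl-3-(4-methylpent-3-en-1-yl)oxiran-2-yl]methanol}
Conditions: Ti(OiPr)4 (5 mol %), L-(+)-diethyl tartrate (7 mol %), t-BuOOH, 4 Å MS, CH2Cl2, −20 °C
Reagents that add atoms: tert-butyl hydroperoxide, CC(C)(C)OO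
Why: Sharpless asymmetric epoxidation, in which the allylic hydroxyl binds to the catalyst formed from Ti(OiPr)4 and the tartrate so that only the 2,3-alkene is oxidised, and L-(+)-diethyl tartrate directs oxygen to the alkene face that gives the (2S,3S)-epoxide, which fixes the configuration of the later carbinol carbon.

Step 2
Reactants: 2 (2S,3S)-2,3-epoxygeraniol
Product: 3 (2S,3R)-3-(chloromethyl)-2-methyl-2-(4-methylpent-3-en-1-yl)oxirane
Conditions: PPh3, CCl4, NaHCO3, reflux
Reagents that add atoms: tetrachloromethane, ClC(Cl)(Cl)Cl
Why: Appel reaction, in which the alkoxyphosphonium ion of the primary alcohol is displaced by chloride at CH2 only, so that neither epoxide carbon is touched (the new descriptor at the CH carbon is a priority effect) and the hydrogen carbonate protects the acid-labile trisubstituted epoxide.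

Step 3
Reactants: 3 (2S,3R)-3-(chloromethyl)-2-methyl-2-(4-methylpent-3-en-1-yl)oxirane
Product: 5 (S)-3,7-dimethyloct-6-en-1-yn-3-ol [(S)-dehydrolinalool], via chloroalkenol 4 (not isolated)
Conditions: n-BuLi (3.2 equiv), THF, −40 → −20 °C; then H2O
Reagents that add atoms: none
Why: base-induced fragmentation of a 2,3-epoxy chloride to a propargylic alcohol, in which lithiation next to chlorine opens the epoxide by beta-elimination to the alkoxide of 4, a second equivalent removes HCl to give the alkyne and a third holds it as the acetylide, while the C3–O bond stays intact so that the S configuration is carried over unchanged.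

Step 4
Reactants: 5 (S)-3,7-dimethyloct-6-en-1-yn-3-ol; 6 tributyltin hydride (Bu3SnH)
Product: 7 (S,E)-3,7-dimethyl-1-(tributylstannyl)octa-1,6-dien-3-ol
Conditions: PdCl2(PPh3)2 (2 mol %), THF, 0 °C → rt, slow addition of 6
Reagents that add atoms: none
Why: palladium-catalysed hydrostannation, a syn addition of H–Sn across the terminal alkyne in which the bulky tertiary carbinol sends tin to the terminal carbon and so should give the E-alkenylstannane, while the trisubstituted alkene and the stereocentre take no part.

Step 5
Reactants: 8 2-hydroxy-3-methoxy-5-methylbenzaldehyde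
Product: 9 2,3-dihydroxy-5-methylbenzaldehyde
Conditions: BBr3 (2.5 equiv), CH2Cl2, −78 °C → rt; then H2O
Reagents that add atoms: none
Why: Lewis-acid cleavage of an aryl methyl ether, in which boron binds the methoxy oxygen, bromide removes the methyl group by SN2 attack and water hydrolyses the aryl borate, a standard demethylation of ortho-vanillin-type aldehydes that spares the formyl group.

Step 6
Reactants: 9 2,3-dihydroxy-5-methylbenzaldehyde
Product: 10 2,3-bis(benzyloxy)-5-methylbenzaldehyde
Conditions: BnBr (2.4 equiv), K2CO3, DMF, 60 °C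
Reagents that add atoms: benzyl bromide, BrCc1ccccc1
Why: Williamson ether synthesis, in which both phenoxides are alkylated by SN2 attack on benzyl bromide, and benzyl is chosen because it can be removed at the end by hydrogenolysis without acid.

Step 7
Reactants: 10 2,3-bis(benzyloxy)-5-methylbenzaldehyde
Product: 11 [2,3-bis(benzyloxy)-5-methylphenyl]methanol
Conditions: NaBH4, MeOH/THF, 0 °C
Reagents that add atoms: none
Why: hydride reduction of an aromatic aldehyde to the benzylic alcohol, to which aryl benzyl ethers are inert.

Step 8
Reactants: 11 [2,3-bis(benzyloxy)-5-methylphenyl]methanol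
Product: 12 1,2-bis(benzyloxy)-3-(bromomethyl)-5-methylbenzene
Conditions: PBr3 (0.4 equiv), Et2O, 0 °C
Reagents that add atoms: phosphorus tribromide, BrP(Br)Br
Why: conversion of a benzylic alcohol into the bromide through its phosphite ester and SN2 attack by bromide, fast at 0 °C at an electron-rich benzylic position, with the sensitive bromide taken on without delay.

Step 9
Reactants: 12 1,2-bis(benzyloxy)-3-(bromomethyl)-5-methylbenzene; 13 ethynylmagnesium bromide (HC≡CMgBr)
Product: 14 1,2-bis(benzyloxy)-5-methyl-3-(prop-2-yn-1-yl)benzene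
Conditions: 13 (3 equiv, THF solution), CuCl (10 mol %), THF, 0 → 50 °C; aq. NH4Cl
Reagents that add atoms: none
Why: copper-catalysed cross-coupling of a benzylic bromide with an alkynyl Grignard reagent, in which the excess of 13 keeps the product from being benzylated a second time and the mildly acidic quench avoids propargyl-to-allene isomerisation.

Step 10
Reactants: 14 1,2-bis(benzyloxy)-5-methyl-3-(prop-2-yn-1-yl)benzene; 15 trichloroacetyl chloride
Product: 17 3-[2,3-bis(benzyloxy)-5-methylbenzyl]-4,4-dichlorocyclobut-2-en-1-one, via dichloroketene 16 (not isolated)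
Conditions: Zn–Cu couple, Et2O/DME, rt, slow addition of 15
Reagents that add atoms: none
Why: zinc removes two chlorines from 15 to give dichloroketene 16, which adds to the terminal alkyne in a thermal [2+2] ketene–alkyne cycloaddition with the alkyne CH carbon bonding to the ketene carbonyl carbon, so that the arylmethyl group ends at C3, while DME ties up ZnCl2 and so suppresses 1,3-chlorine shift and ether cleavage.

Step 11
Reactants: 17 3-[2,3-bis(benzyloxy)-5-methylbenzyl]-4,4-dichlorocyclobut-2-en-1-one
Product: 18 3-[2,3-bis(benzyloxy)-5-methylbenzyl]-4-chlorocyclobut-2-en-1-one (racemic at C4)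
Conditions: Zn dust (1.1 equiv), AcOH, TMEDA, EtOH, −10 → 0 °C
Reagents that add atoms: none
Why: dissolving-metal reduction of an alpha,alpha-dichloro ketone, in which the first C–Cl bond is reduced much faster than the second, so that a limited amount of zinc at low temperature should stop at the monochloride, and TMEDA buffers the zinc salts that would otherwise move the chlorine or the double bond.

Step 12
Reactants: 18 3-[2,3-bis(benzyloxy)-5-methylbenzyl]-4-chlorocyclobut-2-en-1-one; 7 (S,E)-3,7-dimethyl-1-(tributylstannyl)octa-1,6-dien-3-ol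
Product: 22 5-[2,3-bis(benzyloxy)-5-methylbenzyl]-2-[(2S)-2-hydroxy-6-methylhept-5-en-2-yl]phenol, via 4-alkenylcyclobutenone 19 (not isolated), via dienylketene 20 (not isolated), via cyclohexadienone 21 (not isolated)
Conditions: Pd(PPh3)4 (5 mol %), dioxane (degassed), 50 °C, then 100 °C
Reagents that add atoms: none
Why: Zerovalent palladium from Pd(PPh3)4 inserts into the allylic C4–Cl bond of 18, transmetalation with stannane 7 and reductive elimination give 4-alkenylcyclobutenone 19 (ring B C2–C3 bond), and heating opens 19 by conrotatory 4π-electrocyclic cleavage of its C1–C4 bond to dienylketene 20. Ring B then closes by a thermal disrotatory 6π-electrocyclisation between the ketene carbon and the alkene terminus that carries the carbinol (ring B C4–C5 bond), and cyclohexadienone 21 tautomerises to phenol 22 with the gain of aromaticity as driving force. The closest known reaction type is the palladium-catalysed cross-coupling of 4-chlorocyclobutenones with alkenylstannanes followed by thermal ring expansion of the 4-alkenylcyclobutenone to a phenol. No stereocentre is created, since the centres at C4 of 19 and C6 of 21 are lost on aromatisation, and the quaternary carbinol centre brought in with 7 has no bond broken and no hydrogen of its own, so it cannot epimerise. The coupling raises no regiochemical question, because the palladium-bound oxocyclobutenyl unit from 18 has equivalent CH termini at C2 and C4 and either leads to 19; what the step needs is inward rotation of the alkenyl group on ring opening, which is secured because the ring opening is reversible whereas the 6π closure is not, so that the outward ketene returns through 19. The E geometry of the stannane keeps the bulky carbinol on the outside of the closing triene, and the position of every ring B substituent follows from connectivity alone.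

Step 13
Reactants: 22 5-[2,3-bis(benzyloxy)-5-methylbenzyl]-2-[(2S)-2-hydroxy-6-methylhept-5-en-2-yl]phenol
Product: 23 asperchondol A [3-{3-hydroxy-4-[(2S)-2-hydroxy-6-methylheptan-2-yl]benzyl}-5-methylbenzene-1,2-diol]
Conditions: H2 (1 atm), Pd/C (10 wt %), EtOAc, rt; filtration and concentration under argon
Reagents that add atoms: none
Why: heterogeneous catalytic hydrogenation, which should saturate the trisubstituted side-chain alkene and cleave both aryl benzyl ethers by hydrogenolysis, while the acid-free medium keeps the tertiary benzylic alcohol from ionising so that the stereocentre is left as it is.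

Compound list
1 | geraniol | CC(C)=CCC/C(C)=C/CO | starting material
2 | (2S,3S)-2,3-epoxygeraniol, [(2S,3S)-3-methyl-3-(4-methylpent-3-en-1-yl)oxiran-2-yl]methanol | CC(C)=CCC[C@]1(C)O[C@H]1CO | intermediate
3 | (2S,3R)-3-(chloromethyl)-2-methyl-2-(4-methylpent-3-en-1-yl)oxirane | CC(C)=CCC[C@]1(C)O[C@H]1CCl | intermediate
4 | (1E,3S)-1-chloro-3,7-dimethylocta-1,6-dien-3-ol (chloroalkenol, formed as its lithium alkoxide) | CC(C)=CCC[C@](C)(O)/C=C/Cl | intermediate
5 | (S)-3,7-dimethyloct-6-en-1-yn-3-ol, (S)-dehydrolinalool | CC(C)=CCC[C@](C)(O)C#C | intermediate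
6 | tributyltin hydride (Bu3SnH) | CCCC[SnH](CCCC)CCCC | starting material
7 | (S,E)-3,7-dimethyl-1-(tributylstannyl)octa-1,6-dien-3-ol | CC(C)=CCC[C@](C)(O)/C=C/[Sn](CCCC)(CCCC)CCCC | intermediate
8 | 2-hydroxy-3-methoxy-5-methylbenzaldehyde | COc1cc(C)cc(C=O)c1O | starting material
9 | 2,3-dihydroxy-5-methylbenzaldehyde | Cc1cc(O)c(O)c(C=O)c1 | intermediate
10 | 2,3-bis(benzyloxy)-5-methylbenzaldehyde | Cc1cc(OCc2ccccc2)c(OCc2ccccc2)c(C=O)c1 | intermediate
11 | [2,3-bis(benzyloxy)-5-methylphenyl]methanol | Cc1cc(OCc2ccccc2)c(OCc2ccccc2)c(CO)c1 | intermediate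
12 | 1,2-bis(benzyloxy)-3-(bromomethyl)-5-methylbenzene | Cc1cc(OCc2ccccc2)c(OCc2ccccc2)c(CBr)c1 | intermediate
13 | ethynylmagnesium bromide (HC≡CMgBr) | C#C[Mg]Br | starting material
14 | 1,2-bis(benzyloxy)-5-methyl-3-(prop-2-yn-1-yl)benzene | Cc1cc(OCc2ccccc2)c(OCc2ccccc2)c(CC#C)c1 | intermediate
15 | trichloroacetyl chloride | ClC(=O)C(Cl)(Cl)Cl | starting material
16 | dichloroketene | O=C=C(Cl)Cl | intermediate
17 | 3-[2,3-bis(benzyloxy)-5-methylbenzyl]-4,4-dichlorocyclobut-2-en-1-one | Cc1cc(OCc2ccccc2)c(OCc2ccccc2)c(CC2=CC(=O)C2(Cl)Cl)c1 | intermediate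
18 | 3-[2,3-bis(benzyloxy)-5-methylbenzyl]-4-chlorocyclobut-2-en-1-one (racemic at C4) | Cc1cc(OCc2ccccc2)c(OCc2ccccc2)c(CC2=CC(=O)C2Cl)c1 | intermediate
19 | 3-[2,3-bis(benzyloxy)-5-methylbenzyl]-4-[(1E,3S)-3-hydroxy-3,7-dimethylocta-1,6-dien-1-yl]cyclobut-2-en-1-one (C4 undefined) | Cc1cc(OCc2ccccc2)c(OCc2ccccc2)c(CC2=CC(=O)C2/C=C/[C@@](C)(O)CCC=C(C)C)c1 | intermediate
20 | (3Z,5E,7S)-3-[2,3-bis(benzyloxy)-5-methylbenzyl]-7-hydroxy-7,11-dimethyldodeca-1,3,5,10-tetraen-1-one | O=C=C/C(Cc1cc(C)cc(OCc2ccccc2)c1OCc1ccccc1)=C\C=C\[C@@](C)(O)CCC=C(C)C | intermediate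
21 | 3-[2,3-bis(benzyloxy)-5-methylbenzyl]-6-[(2S)-2-hydroxy-6-methylhept-5-en-2-yl]cyclohexa-2,4-dien-1-one (C6 undefined) | O=C1C=C(Cc2cc(C)cc(OCc3ccccc3)c2OCc2ccccc2)C=CC1[C@@](C)(O)CCC=C(C)C | intermediate
22 | 5-[2,3-bis(benzyloxy)-5-methylbenzyl]-2-[(2S)-2-hydroxy-6-methylhept-5-en-2-yl]phenol | Cc1cc(OCc2ccccc2)c(OCc2ccccc2)c(Cc2ccc([C@@](C)(O)CCC=C(C)C)c(O)c2)c1 | intermediate
23 | asperchondol A, 3-{3-hydroxy-4-[(2S)-2-hydroxy-6-methylheptan-2-yl]benzyl}-5-methylbenzene-1,2-diol | Cc1cc(O)c(O)c(Cc2ccc([C@@](C)(O)CCCC(C)C)c(O)c2)c1 | target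

Total step count: 13.
Longest linear sequence: 9 steps (steps 5–13, from aldehyde 8 to 23); the geraniol branch contributes steps 1–4.

Steps most likely to fail

Step 12. The free tertiary hydroxyl may divert the cascade, by adding to the ketene or by retro-aldol-type loss of the side chain from the cyclohexadienone before it tautomerises, and protodestannylation may outrun transmetalation. The fallback masks the hydroxyl, sets out from alkynol 5 and comes back at 22. Silylation of 5 (Et3SiOTf, 2,6-lutidine, CH2Cl2, 0 °C) would give the triethylsilyl ether of the alkynol F1. Hydrostannation as in step 4 would give the silylated stannane F2. Coupling of F2 with 18 under the conditions of step 12 would pass through the silylated 4-alkenylcyclobutenone F3, the silylated dienylketene F4 and the silylated cyclohexadienone F5, none of them isolated, to the silylated phenol F6. Bu4NF in THF would then remove the silyl group and return the route to 22.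

Step 11. The reduction may run on past the monochloride to the chlorine-free cyclobutenone, or zinc salts and amine may shift the chlorine or move the ring double bond toward the benzylic position. The fallback replaces electron transfer at the metal by a radical chain whose extent is fixed by the amount of hydride; it sets out from 17 and comes back at 18. Bu3SnH (1.0 equiv) with AIBN (cat.) in benzene at 70 °C should abstract one chlorine atom and deliver one hydrogen atom. This fallback makes no compound outside the list (F0).

Step 9. The product acetylide may be benzylated a second time, and the basic Grignard medium may isomerise the propargyl arene to the allene. The fallback caps the alkyne with silicon and changes the bond formation to an uncatalysed SN2 alkylation; it sets out from bromide 12 and comes back at 14. Me3SiC≡CLi (commercial THF solution) in THF/DMPU at −78 → 0 °C would give the silyl-capped alkyne F7. Bu4NF buffered with AcOH in THF at 0 °C would then release 14.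

Further compounds
F1 | step 12 | (S)-[(3,7-dimethyloct-6-en-1-yn-3-yl)oxy]triethylsilane | CC(C)=CCC[C@](C)(O[Si](CC)(CC)CC)C#C
F2 | step 12 | (S,E)-{[3,7-dimethyl-1-(tributylstannyl)octa-1,6-dien-3-yl]oxy}triethylsilane | CC(C)=CCC[C@](C)(O[Si](CC)(CC)CC)/C=C/[Sn](CCCC)(CCCC)CCCC
F3 | step 12 | 3-[2,3-bis(benzyloxy)-5-methylbenzyl]-4-{(1E,3S)-3,7-dimethyl-3-[(triethylsilyl)oxy]octa-1,6-dien-1-yl}cyclobut-2-en-1-one | Cc1cc(OCc2ccccc2)c(OCc2ccccc2)c(CC2=CC(=O)C2/C=C/[C@@](C)(O[Si](CC)(CC)CC)CCC=C(C)C)c1
F4 | step 12 | (3Z,5E,7S)-3-[2,3-bis(benzyloxy)-5-methylbenzyl]-7,11-dimethyl-7-[(triethylsilyl)oxy]dodeca-1,3,5,10-tetraen-1-one | O=C=C/C(Cc1cc(C)cc(OCc2ccccc2)c1OCc1ccccc1)=C\C=C\[C@@](C)(O[Si](CC)(CC)CC)CCC=C(C)C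
F5 | step 12 | 3-[2,3-bis(benzyloxy)-5-methylbenzyl]-6-{(2S)-6-methyl-2-[(triethylsilyl)oxy]hept-5-en-2-yl}cyclohexa-2,4-dien-1-one | O=C1C=C(Cc2cc(C)cc(OCc3ccccc3)c2OCc2ccccc2)C=CC1[C@@](C)(O[Si](CC)(CC)CC)CCC=C(C)C
F6 | step 12 | 5-[2,3-bis(benzyloxy)-5-methylbenzyl]-2-{(2S)-6-methyl-2-[(triethylsilyl)oxy]hept-5-en-2-yl}phenol | Cc1cc(OCc2ccccc2)c(OCc2ccccc2)c(Cc2ccc([C@@](C)(O[Si](CC)(CC)CC)CCC=C(C)C)c(O)c2)c1
F0 | step 11 | none | none
F7 | step 9 | {3-[2,3-bis(benzyloxy)-5-methylphenyl]prop-1-yn-1-yl}trimethylsilane | Cc1cc(OCc2ccccc2)c(OCc2ccccc2)c(CC#C[Si](C)(C)C)c1
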